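**Retrosynthetic overview**
1. Scirpusin C (7) is the dehydrodimer of (E)-3,3',4,5,5'-pentahydroxystilbene (4). The cuts are C3–C3a (C8 of one monomer to C2' of the pyrogallol ring of the other) and O1–C2 (pyrogallol 3'-OH to C7).
2. Forward, in one flask: the pyrogallol ring of one molecule of 4 is oxidised to hydroxy-ortho-quinone 5; C8 of a second molecule of 4 adds to it (C–C bond, sets C3) and gives para-quinone methide 6; the neighbouring phenol closes onto 6 (sets C2 trans). The dihydrofuran is the only ring formed; a chiral phosphoric acid controls the absolute configuration.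
3. 4 comes from pentamethyl ether 3 by global demethylation; 3 comes from aldehyde 1 and phosphonate 2 by Horner–Wadsworth–Emmons olefination.

Assumption: the (R)-configured phosphoric acid is taken to give the (2S,3S) series; this sense of induction is a prediction, and the (S)-acid is used under the same conditions if it proves opposite.

**Step 1**
Reactants: 1 3,4,5-trimethoxybenzaldehyde; 2 diethyl (3,5-dimethoxybenzyl)phosphonate
Product: 3 (E)-3,3',4,5,5'-pentamethoxystilbene
Conditions: KOtBu (1.2 equiv), THF, 0 °C to rt; recrystallise from EtOH
Reagents that add atoms: none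
Why: Horner–Wadsworth–Emmons olefination of an aromatic aldehyde with a benzylphosphonate is reliably E-selective, and recrystallisation removes any trace of Z isomer.

**Step 2**
Reactants: 3 (E)-3,3',4,5,5'-pentamethoxystilbene
Product: 4 (E)-3,3',4,5,5'-pentahydroxystilbene
Conditions: BBr3 (8 equiv), CH2Cl2, −78 °C to rt, Ar, dark; then ice-water
Reagents that add atoms: none
Why: Lewis-acid aryl methyl ether cleavage (BBr3 complexes each ether oxygen and bromide removes the methyl group by SN2) leaves the trans olefin untouched, and hydrolytic work-up under argon releases the pentaphenol.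

**Step 3**
Reactants: 4 (E)-3,3',4,5,5'-pentahydroxystilbene (two molecules)
Product: 7 scirpusin C, via hydroxy-ortho-quinone 5 (not isolated), via para-quinone methide 6 (not isolated)
Conditions: PhI(OAc)2 (0.5 equiv per 4, added over 4 h), (R)-3,3'-bis(2,4,6-triisopropylphenyl)-1,1'-binaphthyl-2,2'-diyl hydrogen phosphate (10 mol%), EtOAc/MeCN 4:1, −40 °C, Ar, dark
Reagents that add atoms: none
Why: Proposed new method: a biomimetic oxidative formal [3+2] dehydrodimerisation (Michael addition/oxa-Michael cascade) in which PhI(OAc)2 dehydrogenates the pyrogallol ring of half of 4 to quinone 5; the chiral phosphoric acid hydrogen-bonds a quinone carbonyl and the 4'-OH of a second molecule of 4, whose C8 (a vinylogous para-phenol carbon) adds to the quinone ring carbon next to the styryl group (the reverse pairing, pyrogallol C2' of 4 adding 1,6 to the styryl terminus of 5, makes the same bond), so that quinone methide 6 forms with C3 set inside the chiral hydrogen-bonded complex, and 5-exo oxa-Michael closure of the adjacent regenerated phenol onto the quinone methide, anti to the 3-aryl group, sets C2 trans (also the thermodynamic isomer, since the closure is reversible under acid); the closest known reaction types are the domino Michael addition/cyclisation of in situ generated catechol ortho-quinones with carbon nucleophiles to benzofurans, the chiral phosphoric acid catalysed tandem oxidation/[3+2] annulation of hydroquinones or quinones with hydroxystyrenes and enecarbamates, and the oxidative dimerisation of resveratrol to ε-viniferin.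

**Compound list**
1 | 3,4,5-trimethoxybenzaldehyde | COc1cc(C=O)cc(OC)c1OC | starting material
2 | diethyl (3,5-dimethoxybenzyl)phosphonate | CCOP(=O)(Cc1cc(OC)cc(OC)c1)OCC | starting material
3 | 1,2,3-trimethoxy-5-[(E)-2-(3,5-dimethoxyphenyl)ethenyl]benzene, (E)-3,3',4,5,5'-pentamethoxystilbene | COc1cc(/C=C/c2cc(OC)c(OC)c(OC)c2)cc(OC)c1 | intermediate
4 | 5-[(E)-2-(3,5-dihydroxyphenyl)ethenyl]benzene-1,2,3-triol, (E)-3,3',4,5,5'-pentahydroxystilbene | Oc1cc(O)cc(/C=C/c2cc(O)c(O)c(O)c2)c1 | intermediate
5 | 3-hydroxy-5-[(E)-2-(3,5-dihydroxyphenyl)ethenyl]cyclohexa-3,5-diene-1,2-dione, hydroxy-ortho-quinone of 4 (not isolated) | O=C1C(=O)C(O)=CC(/C=C/c2cc(O)cc(O)c2)=C1 | intermediate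
6 | 4-{(2S)-2-(3,5-dihydroxyphenyl)-2-[6-[(E)-2-(3,5-dihydroxyphenyl)ethenyl]-2,3,4-trihydroxyphenyl]ethylidene}-2,6-dihydroxycyclohexa-2,5-dien-1-one, para-quinone methide (not isolated) | Oc1cc(O)cc(/C=C/c2cc(O)c(O)c(O)c2[C@H](c2cc(O)cc(O)c2)C=C2C=C(O)C(=O)C(O)=C2)c1 | intermediate
7 | 5-[(2S,3S)-4-[(E)-2-(3,5-dihydroxyphenyl)ethenyl]-6,7-dihydroxy-2-(3,4,5-trihydroxyphenyl)-2,3-dihydro-1-benzofuran-3-yl]benzene-1,3-diol, scirpusin C (2,3-trans) | Oc1cc(O)cc(/C=C/c2cc(O)c(O)c3c2[C@H](c2cc(O)cc(O)c2)[C@@H](c2cc(O)c(O)c(O)c2)O3)c1 | target

**Totals and risks**
Total step count: 3. Longest linear sequence: 3 (1 → 3 → 4 → 7).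

With three steps, all three are ranked, from most to least likely to fail: the dimerisation (step 3), the demethylation (step 2), the olefination (step 1).

Risk 1, the dimerisation (step 3). Only substoichiometric oxidant is used; the run is stopped near half conversion and unreacted 4 is recovered. The ways it can fail are:
- The resorcinol ring of 4 acts as the nucleophile and gives the regioisomeric dihydrobenzofuran fused to ring A.
- The quinone oxygens add across the olefin and give a 1,4-benzodioxane.
- Two pyrogallol rings couple with each other (biaryl or benzotropolone).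
- The product, itself a catechol and a pyrogallol, is oxidised further.
- The many free hydroxyl groups and the polar solvent erode the enantioselectivity.

The fallback sets out from 4 and comes back at 7. It gives up asymmetric catalysis and optimises the quinone coupling for regiochemistry alone, and both the medium and the source of enantiopurity change. Compound 4 is oxidised with Ag2O (0.5 equiv) in 1,1,1,3,3,3-hexafluoropropan-2-ol at 0 °C, a medium that favours C–C over C–O bond formation of quinone and quinone methide electrophiles but cannot transmit chirality. The trans dimer is then obtained as a racemate, that is 7 together with the (2R,3R)-enantiomer of scirpusin C F1. The racemate is freed of regioisomeric dimers by reversed-phase C18 HPLC, and the enantiomers are separated on a preparative amylose tris(3,5-dimethylphenylcarbamate) column. Compound 7 is identified by its CD spectrum and rotation against the natural product.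

Risk 2, the demethylation (step 2). Five ether cleavages on an electron-rich stilbene may stop at partially methylated material. The HBr formed can add to or isomerise the olefin, and the pentaphenol is air-sensitive on work-up.

The fallback sets out from 1 and comes back at 4, by-passing 3. The methyl groups are removed before any olefin exists: 1 is treated with BBr3 (CH2Cl2, −78 °C to rt) to give 3,4,5-trihydroxybenzaldehyde F2. F2 is then condensed with commercial 3,5-dihydroxyphenylacetic acid under amine-mediated Perkin/Knoevenagel conditions (piperidine, N-methylimidazole, polyethylene glycol, microwave, 160 °C, Ar). The (E)-2-(3,5-dihydroxyphenyl)-3-(3,4,5-trihydroxyphenyl)prop-2-enoic acid F3 formed in the flask loses CO2 through the para-quinone methide opened by its 4-OH group. This gives the E-stilbene 4 without any protecting group.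

Risk 3, the olefination (step 1). This is the least likely to fail; the concerns are incomplete conversion of the electron-rich aldehyde or a Z-containing mixture that does not crystallise cleanly.

The fallback sets out from 1 and comes back at 3. The olefin is made by palladium-catalysed coupling instead of carbonyl olefination. Wittig methylenation of 1 (MePPh3Br, KOtBu, THF, 0 °C) gives 5-ethenyl-1,2,3-trimethoxybenzene F4. F4 is joined to commercial 1-bromo-3,5-dimethoxybenzene by a Mizoroki–Heck reaction (Pd(OAc)2, P(o-tol)3, Et3N, DMF, 110 °C). Syn insertion followed by syn β-hydride elimination gives the E-stilbene 3 directly.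

**Further compounds**
F1 | step 3 | (2R,3R)-enantiomer of scirpusin C | Oc1cc(O)cc(/C=C/c2cc(O)c(O)c3c2[C@@H](c2cc(O)cc(O)c2)[C@H](c2cc(O)c(O)c(O)c2)O3)c1
F2 | step 2 | 3,4,5-trihydroxybenzaldehyde | O=Cc1cc(O)c(O)c(O)c1
F3 | step 2 | (E)-2-(3,5-dihydroxyphenyl)-3-(3,4,5-trihydroxyphenyl)prop-2-enoic acid | OC(=O)/C(=C/c1cc(O)c(O)c(O)c1)c1cc(O)cc(O)c1
F4 | step 1 | 5-ethenyl-1,2,3-trimethoxybenzene | COc1cc(C=C)cc(OC)c1OC
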